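**Strategy**

The plan cuts the target at C10=C11 after raising that bond to an alkyne. This alkene belongs to two rings at once: in the 14-membered carbocycle (C1–C14) it is E, in the 7-membered lactone (C10–C14, O, C15) it is cis. A C10≡C11 cycloalkyne carries no geometry, and a silicon hydride tethered to the C14 oxygen later adds trans across it to deliver exactly that arrangement. Ring-closing alkyne metathesis therefore builds the carbocycle in one operation from an acyclic diyne with two methyl-capped alkynes, which already holds the (4E,6E)-diene, the C1 acetate, the free tertiary C14 hydroxyl and both stereocentres.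

Key step: step 11

Remark on the chemistry: atoms are numbered C1 (CHOAc) to C14 (methyl carbinol) round the carbocycle, with C15 the lactone carbonyl on C10. Read this way the target is (1R,14S) with a 4E,6E diene, and C10=C11 is Z by CIP (C15 and C12 cis).

**Route**

Step 1
Reactants: 1 5-bromopent-2-yne
Product: 2 pent-3-ynylmagnesium bromide (titrated stock solution in Et2O)
Conditions: Mg turnings (1.3 equiv, I2-activated), Et2O, gentle reflux → rt; titrated and stored under Ar
Reagents that add atoms: magnesium, [Mg]
Why: Grignard formation by insertion of magnesium into the primary C–Br bond leaves the internal alkyne alone, and one ethereal stock solution then serves both organocopper steps of the route.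

Step 2
Reactants: 2 pent-3-ynylmagnesium bromide; 3 ethyl but-2-ynoate
Product: 6 ethyl (2E)-3-methylnon-2-en-7-ynoate, via bromomagnesium bis(pent-3-ynyl)cuprate 4 (not isolated), via alkenylcuprate adduct 5 (not isolated)
Conditions: 2 (2.4 equiv), CuI (1.2 equiv), THF/Et2O, −40 °C; then 3 (1.0 equiv), −78 °C; MeOH quench at −78 °C; aq. NH4Cl
Reagents that add atoms: none
Why: Conjugate addition of a dialkylcuprate to an alkynoate is a syn carbocupration, so the pentynyl group and copper end up cis, and protonation at −78 °C, before the alkenylcuprate can isomerise, should give the E enoate.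

Step 3
Reactants: 6 ethyl (2E)-3-methylnon-2-en-7-ynoate
Product: 7 (2E)-3-methylnon-2-en-7-yn-1-ol
Conditions: i-Bu2AlH (2.2 equiv), CH2Cl2, −78 → 0 °C
Reagents that add atoms: none
Why: 1,2-Reduction of an α,β-unsaturated ester by i-Bu2AlH at low temperature should give the allylic alcohol without touching the alkyne or the alkene geometry.

Step 4
Reactants: 7 (2E)-3-methylnon-2-en-7-yn-1-ol
Product: 8 [(2R,3R)-3-methyl-3-(pent-3-yn-1-yl)oxiran-2-yl]methanol
Conditions: Ti(OiPr)4 (10 mol %), D-(−)-diethyl tartrate (12 mol %), t-BuOOH (2 equiv), 4 Å molecular sieves, CH2Cl2, −20 °C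
Reagents that add atoms: tert-butyl hydroperoxide, CC(C)(C)OO
Why: Katsuki–Sharpless asymmetric epoxidation of an E allylic alcohol, in which the D-(−)-tartrate catalyst should give the (2R,3R)-epoxide (mirror image of the 2S,3S series from the L-(+)-ester), setting the future C1 centre and the face of C14.

Step 5
Reactants: 8 [(2R,3R)-3-methyl-3-(pent-3-yn-1-yl)oxiran-2-yl]methanol; 9 1-(trimethylsilyl)propyne
Product: 12 trimethyl{4-[(2R,3R)-3-methyl-3-(pent-3-yn-1-yl)oxiran-2-yl]but-1-yn-1-yl}silane, via epoxy triflate 10 (not isolated), via 3-lithio-1-(trimethylsilyl)prop-1-yne 11 (not isolated)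
Conditions: n-BuLi (1.0 equiv), Et2O, −78 °C; Tf2O (1.05 equiv), −78 °C; then 11 (from 9, n-BuLi, THF, −20 °C; 1.5 equiv), DMPU, −78 → −40 °C
Reagents that add atoms: none
Why: SN2 alkylation of a primary triflate by the propargylic carbanion of a silylpropyne is much faster at −78 °C than opening of the hindered trisubstituted epoxide, so C2–C3 should form with both epoxide centres untouched.

Step 6
Reactants: 12 trimethyl{4-[(2R,3R)-3-methyl-3-(pent-3-yn-1-yl)oxiran-2-yl]but-1-yn-1-yl}silane
Product: 13 (5R,6S)-6-methyl-1-(trimethylsilyl)undeca-1,9-diyne-5,6-diol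
Conditions: HClO4 (5 mol %, aq.), THF/H2O (3:1), 0 °C → rt
Reagents that add atoms: water, O
Why: Acid-catalysed hydrolysis of a trisubstituted epoxide is a borderline SN2 opening in which water attacks the tertiary carbon anti to the departing oxygen, so C14 should be inverted to S while C1 keeps the R configuration from step 4.

Step 7
Reactants: 13 (5R,6S)-6-methyl-1-(trimethylsilyl)undeca-1,9-diyne-5,6-diol
Product: 14 (5R,6S)-6-methylundeca-1,9-diyne-5,6-diol
Conditions: K2CO3 (0.2 equiv), MeOH, rt
Reagents that add atoms: none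
Why: Base-catalysed protodesilylation of an alkynylsilane by methanol should free the terminal alkyne and leave the diol and the methyl-capped alkyne alone.

Step 8
Reactants: 2 pent-3-ynylmagnesium bromide; 15 3-methylbut-1-yne
Product: 18 (1E)-1-iodo-2-(propan-2-yl)hept-1-en-5-yne, via pent-3-ynylcopper 16 (not isolated), via alkenylcopper 17 (not isolated)
Conditions: 2 (1.0 equiv), CuBr·SMe2 (1.0 equiv), Et2O/Me2S, −45 °C; 15 (1.2 equiv), −25 °C; I2 (1.1 equiv), THF, −50 → 0 °C
Reagents that add atoms: iodine, II
Why: Normant carbocupration adds the pentynyl group to the internal carbon and copper to the terminal carbon of the alkyne on the same side, and iodinolysis with retention should give the iodide with iodine cis to the pentynyl chain, which is the C6=C7 geometry of the target.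

Step 9
Reactants: 14 (5R,6S)-6-methylundeca-1,9-diyne-5,6-diol; 18 (1E)-1-iodo-2-(propan-2-yl)hept-1-en-5-yne
Product: 20 (6E,8E,12R,13S)-9,13-dimethyl-6-(propan-2-yl)octadeca-6,8-diene-2,16-diyne-12,13-diol, via alkenylalane 19 (not isolated)
Conditions: AlMe3 (5 equiv), Cp2ZrCl2 (0.25 equiv), CH2Cl2, 0 °C → rt; volatiles removed; 18, Pd(PPh3)4 (5 mol %), ZnCl2 (0.2 equiv), THF, rt; aqueous KNa tartrate work-up
Reagents that add atoms: trimethylaluminium, C[Al](C)C
Why: Negishi zirconium-catalysed carboalumination adds methyl and aluminium syn to the terminal alkyne only (internal alkynes react far more slowly, and the two hydroxyls are masked in the flask as aluminium alkoxides), and palladium-catalysed cross-coupling of the E alkenylalane with the iodide proceeds with retention on both partners to give the E,E diene.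

Step 10
Reactants: 20 (6E,8E,12R,13S)-9,13-dimethyl-6-(propan-2-yl)octadeca-6,8-diene-2,16-diyne-12,13-diol
Product: 21 (6E,8E,12R,13S)-13-hydroxy-9,13-dimethyl-6-(propan-2-yl)octadeca-6,8-diene-2,16-diyn-12-yl acetate
Conditions: Ac2O (1.5 equiv), pyridine, DMAP (5 mol %), CH2Cl2, 0 °C → rt
Reagents that add atoms: acetic anhydride, CC(=O)OC(C)=O
Why: DMAP-catalysed acylation distinguishes the secondary C1 hydroxyl from the tertiary C14 hydroxyl on steric grounds, and a secondary acetate next to a tertiary alcohol has no driving force to migrate.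

Step 11
Reactants: 21 (6E,8E,12R,13S)-13-hydroxy-9,13-dimethyl-6-(propan-2-yl)octadeca-6,8-diene-2,16-diyn-12-yl acetate
Product: 22 (1R,4E,6E,14S)-14-hydroxy-4,14-dimethyl-7-(propan-2-yl)cyclotetradeca-4,6-dien-10-yn-1-yl acetate
Conditions: Mo(≡CC6H4-4-OMe)(OSiPh3)3 (10 mol %), 5 Å molecular sieves, toluene (2 mM), 80 °C
Reagents that add atoms: none
Why: The molybdenum alkylidyne adds to each methyl-capped alkyne in a [2+2] sense to give molybdacyclobutadienes whose cycloreversion exchanges the alkylidyne ends, and uptake of but-2-yne by the 5 Å sieves drives the sequence forward. The closest known reaction type is ring-closing alkyne metathesis of methyl-capped diynes to macrocyclic cycloalkynes with triphenylsilanolate molybdenum alkylidynes. The one ring formed, the 14-membered carbocycle, is closed end to end by making C10≡C11; no stereocentre is created and C1 and C14 are remote from the reacting carbons. The step needs selectivity for alkynes over the diene, which the alkylidyne provides because it does not engage olefins, and for cyclization over oligomerization, which the methyl caps and high dilution secure. The acetate is a known spectator, and the C14 hydroxyl sits on a fully substituted carbon next to the acetoxy-bearing C1, so its exchange with the bulky silanolate ligands should be slow.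

Step 12
Reactants: 22 (1R,4E,6E,14S)-14-hydroxy-4,14-dimethyl-7-(propan-2-yl)cyclotetradeca-4,6-dien-10-yn-1-yl acetate
Product: 23 (1R,4E,6E,14S)-14-[(dimethylsilyl)oxy]-4,14-dimethyl-7-(propan-2-yl)cyclotetradeca-4,6-dien-10-yn-1-yl acetate
Conditions: HMe2SiCl (2 equiv), Et3N (3 equiv), DMAP (10 mol %), CH2Cl2, 0 °C → rt
Reagents that add atoms: chlorodimethylsilane, C[SiH](C)Cl
Why: O-Silylation of the tertiary alcohol by the small chlorosilane under amine and DMAP catalysis installs the Si–H tether while acetate, diene and alkyne stay inert.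

Step 13
Reactants: 23 (1R,4E,6E,14S)-14-[(dimethylsilyl)oxy]-4,14-dimethyl-7-(propan-2-yl)cyclotetradeca-4,6-dien-10-yn-1-yl acetate
Product: 24 bicyclic siloxane (seven-membered 2,2-dimethyl-1-oxa-2-silacyclohept-3-ene spanning C14–O and C10–Si, C10=C11 Z, C1 acetate kept)
Conditions: [Cp*Ru(MeCN)3]PF6 (5 mol %), CH2Cl2, 0 °C → rt
Reagents that add atoms: none
Why: Cationic ruthenium-catalysed intramolecular trans-hydrosilylation of a bishomopropargylic silyl ether runs in the 7-endo-dig mode, so silicon should land on C10 and hydrogen on C11 on opposite sides, which is the cis-in-lactone, E-in-carbocycle geometry.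

Step 14
Reactants: 24 bicyclic siloxane
Product: 26 (1R,4E,6E,10Z,14S)-14-hydroxy-10-iodo-4,14-dimethyl-7-(propan-2-yl)cyclotetradeca-4,6,10-trien-1-yl acetate, via O-silylated iodoalkene 25 (not isolated)
Conditions: NIS (1.0 equiv), 2,6-lutidine (0.5 equiv), (CF3)2CHOH, 0 °C, dark; solvent removed cold; HF·pyridine, THF, 0 °C
Reagents that add atoms: N-iodosuccinimide, O=C1CCC(=O)N1I
Why: Iododesilylation in a fluoroalcohol replaces silicon by iodine with retention through ipso attack at C10 and a β-silyl cation, fluoride then cleaves the remaining O–Si bond, and the buffered, brief, cold conditions are chosen to spare the diene.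

Step 15
Reactants: 26 (1R,4E,6E,10Z,14S)-14-hydroxy-10-iodo-4,14-dimethyl-7-(propan-2-yl)cyclotetradeca-4,6,10-trien-1-yl acetate
Product: 27 target lactone CNP0291129.1
Conditions: Pd(PPh3)4 (10 mol %), CO (1 atm), Et3N (3 equiv), DMAP (0.2 equiv), MeCN, 65 °C
Reagents that add atoms: carbon monoxide, [C-]#[O+]
Why: Carbonylative lactonization, in which zerovalent palladium inserts into the alkenyl C–I bond, CO insertion gives an acylpalladium, and the C14 hydroxyl held cis across C10=C11 captures it to close the seven-membered unsaturated lactone.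

**Compound list**

1 | 5-bromopent-2-yne | CC#CCCBr | starting material
2 | pent-3-ynylmagnesium bromide (titrated Et2O stock solution) | CC#CCC[Mg]Br | intermediate
3 | ethyl but-2-ynoate | CC#CC(=O)OCC | starting material
4 | bromomagnesium bis(pent-3-ynyl)cuprate | CC#CCC[Cu-]CCC#CC.[Mg+]Br | intermediate
5 | bromomagnesium [(1Z)-1-(ethoxycarbonyl)-2-methyloct-1-en-6-yn-1-yl](pent-3-ynyl)cuprate (alkenylcuprate adduct, Cu cis to the new pentynyl group) | CCOC(=O)/C([Cu-]CCC#CC)=C(\C)CCC#CC.[Mg+]Br | intermediate
6 | ethyl (2E)-3-methylnon-2-en-7-ynoate | CCOC(=O)/C=C(\C)CCC#CC | intermediate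
7 | (2E)-3-methylnon-2-en-7-yn-1-ol | OC/C=C(\C)CCC#CC | intermediate
8 | [(2R,3R)-3-methyl-3-(pent-3-yn-1-yl)oxiran-2-yl]methanol | OC[C@H]1O[C@]1(C)CCC#CC | intermediate
9 | 1-(trimethylsilyl)propyne | CC#C[Si](C)(C)C | starting material
10 | [(2R,3R)-3-methyl-3-(pent-3-yn-1-yl)oxiran-2-yl]methyl trifluoromethanesulfonate | O=S(=O)(OC[C@H]1O[C@]1(C)CCC#CC)C(F)(F)F | intermediate
11 | 3-lithio-1-(trimethylsilyl)prop-1-yne | [Li]CC#C[Si](C)(C)C | intermediate
12 | trimethyl{4-[(2R,3R)-3-methyl-3-(pent-3-yn-1-yl)oxiran-2-yl]but-1-yn-1-yl}silane | C[Si](C)(C)C#CCC[C@H]1O[C@]1(C)CCC#CC | intermediate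
13 | (5R,6S)-6-methyl-1-(trimethylsilyl)undeca-1,9-diyne-5,6-diol | C[Si](C)(C)C#CCC[C@@H](O)[C@@](C)(O)CCC#CC | intermediate
14 | (5R,6S)-6-methylundeca-1,9-diyne-5,6-diol | C#CCC[C@@H](O)[C@@](C)(O)CCC#CC | intermediate
15 | 3-methylbut-1-yne | CC(C)C#C | starting material
16 | pent-3-ynylcopper (as its MgBr2 complex) | CC#CCC[Cu] | intermediate
17 | [(1E)-2-(propan-2-yl)hept-1-en-5-yn-1-yl]copper | [Cu]/C=C(/C(C)C)CCC#CC | intermediate
18 | (1E)-1-iodo-2-(propan-2-yl)hept-1-en-5-yne | I/C=C(/C(C)C)CCC#CC | intermediate
19 | dimethyl[(1E,5R,6S)-5,6-bis(dimethylaluminooxy)-2,6-dimethylundec-1-en-9-yn-1-yl]alane | C[Al](C)/C=C(\C)CC[C@@H](O[Al](C)C)[C@@](C)(O[Al](C)C)CCC#CC | intermediate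
20 | (6E,8E,12R,13S)-9,13-dimethyl-6-(propan-2-yl)octadeca-6,8-diene-2,16-diyne-12,13-diol | O[C@@H]([C@@](C)(O)CCC#CC)CC/C(C)=C/C=C(/C(C)C)CCC#CC | intermediate
21 | (6E,8E,12R,13S)-13-hydroxy-9,13-dimethyl-6-(propan-2-yl)octadeca-6,8-diene-2,16-diyn-12-yl acetate (metathesis precursor) | CC(=O)O[C@@H]([C@@](C)(O)CCC#CC)CC/C(C)=C/C=C(/C(C)C)CCC#CC | intermediate
22 | (1R,4E,6E,14S)-14-hydroxy-4,14-dimethyl-7-(propan-2-yl)cyclotetradeca-4,6-dien-10-yn-1-yl acetate (metathesis product) | CC(=O)O[C@@H]1CC/C(C)=C/C=C(/C(C)C)CCC#CCC[C@]1(C)O | intermediate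
23 | (1R,4E,6E,14S)-14-[(dimethylsilyl)oxy]-4,14-dimethyl-7-(propan-2-yl)cyclotetradeca-4,6-dien-10-yn-1-yl acetate | CC(=O)O[C@@H]1CC/C(C)=C/C=C(/C(C)C)CCC#CCC[C@]1(C)O[SiH](C)C | intermediate
24 | bicyclic siloxane: carbocycle of 22 with C10≡C11 turned into C10=C11 (Z), SiMe2 on C10 bonded to the C14 oxygen (seven-membered oxasilacycle), C1 acetate | CC(=O)O[C@@H]1CC/C(C)=C/C=C(/C(C)C)CCC2=CCC[C@]1(C)O[Si]2(C)C | intermediate
25 | (10Z)-10-iodo trienyl acetate of 26 carrying a (hexafluoropropan-2-yloxy)dimethylsilyl group on the C14 oxygen | CC(=O)O[C@@H]1CC/C(C)=C/C=C(/C(C)C)CC/C(I)=C/CC[C@]1(C)O[Si](C)(C)OC(C(F)(F)F)C(F)(F)F | intermediate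
26 | (1R,4E,6E,10Z,14S)-14-hydroxy-10-iodo-4,14-dimethyl-7-(propan-2-yl)cyclotetradeca-4,6,10-trien-1-yl acetate | CC(=O)O[C@@H]1CC/C(C)=C/C=C(/C(C)C)CC/C(I)=C/CC[C@]1(C)O | intermediate
27 | target CNP0291129.1: (1R,14S) carbocycle with C1 acetate, 4E,6E diene, 7-isopropyl, and the C14–O–C15(=O)–C10 lactone bridge across C10=C11 | CC(=O)O[C@@H]1CC/C(C)=C/C=C(/C(C)C)CCC2=CCC[C@]1(C)OC2=O | target

**Step count**

Total: 15 steps. Longest linear sequence: 14 steps (steps 1–7 and 9–15). Step 8 is a one-step branch that draws on the Grignard stock solution 2 from step 1.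

**Steps most likely to fail**

Step 14. The electrophilic iodine source may iodinate or isomerise the electron-rich C4–C7 diene faster than it cleaves the C10–Si bond, and a long-lived β-silyl cation could erode the C10=C11 geometry. The fallback sets out from cycloalkyne 22 and so also bypasses steps 12 and 13. Ruthenium-catalysed trans-hydrostannation (Bu3SnH, [Cp*RuCl]4 cat., CH2Cl2, rt) would give the C10 tributylstannyl alkene F1. Tin–iodine exchange with I2 in CH2Cl2 at −78 °C, which is fast enough to leave a diene untouched and proceeds with retention, then comes back to the route at iodide 26. Regiocontrol between C10 and C11 is not assured in this hydrostannation, so chromatographic enrichment would be needed.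

Step 15. Capture of the acylpalladium by the hindered tertiary C14 hydroxyl may be slower than its reduction or decomposition. The fallback sets out from iodide 26. CO-free aryloxycarbonylation with 2,4,6-trichlorophenyl formate (Pd(OAc)2, Xantphos, Et3N, toluene, rt) would give the 2,4,6-trichlorophenyl ester F2 with the C14 hydroxyl still free. Heating F2 with DMAP and i-Pr2NEt in toluene would then close the ring by intramolecular acyl transfer and come back at target 27. This separates the C–C bond formation from the slow C–O bond formation.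

Step 11. Exchange of the free C14 hydroxyl with the silanolate ligands may stall the catalyst, or oligomerization may outrun ring closure. The fallback sets out from precursor 21. Silylation (Et3SiOTf, 2,6-lutidine, CH2Cl2, −78 °C) would give the triethylsilyl ether diyne F3. The same metathesis at the same dilution would give the silylated cycloalkyne F4, and HF·pyridine in THF would remove the silyl group and come back at cycloalkyne 22.

**Further compounds**

F1 | step 14 | (1R,4E,6E,10Z,14S)-14-hydroxy-4,14-dimethyl-7-(propan-2-yl)-10-(tributylstannyl)cyclotetradeca-4,6,10-trien-1-yl acetate | CC(=O)O[C@@H]1CC/C(C)=C/C=C(/C(C)C)CC/C(=C/CC[C@]1(C)O)[Sn](CCCC)(CCCC)CCCC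
F2 | step 15 | 2,4,6-trichlorophenyl ester of the C10 carboxylic acid of the seco-lactone (C10=C11 Z, C14 hydroxyl free, C1 acetate) | CC(=O)O[C@@H]1CC/C(C)=C/C=C(/C(C)C)CC/C(=C/CC[C@]1(C)O)C(=O)Oc1c(Cl)cc(Cl)cc1Cl
F3 | step 11 | triethylsilyl ether of 21 at the C14 oxygen | CC(=O)O[C@@H]([C@@](C)(O[Si](CC)(CC)CC)CCC#CC)CC/C(C)=C/C=C(/C(C)C)CCC#CC
F4 | step 11 | triethylsilyl ether of 22 at the C14 oxygen | CC(=O)O[C@@H]1CC/C(C)=C/C=C(/C(C)C)CCC#CCC[C@]1(C)O[Si](CC)(CC)CC
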